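The route rests on cutting ring B (C5–C10) at C7–C8 and C9–C10. A ring A vinylcyclohexene supplies the diene C10=C5–C6=C7, and a but-2-ynoate supplies C8≡C9 together with C17 and C11. The ynoate is hung as an ester on the C2 oxygen, the future ketone, exploiting the 1,3-relationship of C2 and C10 in ring A. One intramolecular Diels–Alder reaction then closes ring B and a temporary C11–O–C2 δ-lactone, forms both bonds and sets quaternary C10 from the C2 stereocentre. The precursor is a monocyclic dienyl but-2-ynoate, three steps from actinol.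

Key step: step 4

Assumption: (4R,6R)-actinol 1 is taken as a purchasable industrial zeaxanthin intermediate; ring atoms are called by labdane numbers (ring A = C1–C5 and C10, ring B = C5–C10, C17 on C8, C20 on C10, C11–C16 the side chain).

Step 1
Reactants: 1 (4R,6R)-4-hydroxy-2,2,6-trimethylcyclohexan-1-one (actinol)
Product: 2 (1S,4R,6R)-1-ethenyl-2,2,6-trimethylcyclohexane-1,4-diol
Conditions: CH2=CHMgBr (3.5 equiv), CeCl3, THF, −78 °C to 0 °C; aq NH4Cl
Reagents that add atoms: vinylmagnesium bromide, C=C[Mg]Br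
Why: Cerium-assisted Grignard 1,2-addition to the hindered, enolizable ketone should give the tertiary allylic alcohol; the configuration drawn at the new carbinol carbon (attack opposite the axial C2 methyl) is of no consequence because step 3 removes it.

Step 2
Reactants: 2 (1S,4R,6R)-1-ethenyl-2,2,6-trimethylcyclohexane-1,4-diol; 3 but-2-ynoic acid
Product: 4 (1S,4S,5R)-4-ethenyl-4-hydroxy-3,3,5-trimethylcyclohexyl but-2-ynoate
Conditions: PPh3, DIAD, THF, 0 °C to rt (betaine formed before the acid and the diol are added)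
Reagents that add atoms: none
Why: The Mitsunobu esterification touches only the secondary hydroxyl and runs with SN2 inversion, so it turns the (R) carbinol of actinol into the (S) ester oxygen (labdane C2) that the key step needs and installs the dienophile in the same operation.

Step 3
Reactants: 4 (1S,4S,5R)-4-ethenyl-4-hydroxy-3,3,5-trimethylcyclohexyl but-2-ynoate
Product: 5 (1S)-4-ethenyl-3,5,5-trimethylcyclohex-3-en-1-yl but-2-ynoate
Conditions: Martin sulfurane (Ph2S[OC(CF3)2Ph]2), CH2Cl2, 0 °C to rt
Reagents that add atoms: none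
Why: Martin sulfurane dehydrates the tertiary allylic alcohol under neutral conditions that spare the ynoate, and the only β-hydrogen (on the methyl-bearing ring carbon) leads to the conjugated 1-vinylcyclohexene C10=C5–C6=C7.

Step 4
Reactants: 5 (1S)-4-ethenyl-3,5,5-trimethylcyclohex-3-en-1-yl but-2-ynoate
Product: 6 (7R,8aR)-7-hydroxy-2,5,5,8a-tetramethyl-3,5,6,7,8,8a-hexahydronaphthalene-1-carboxylic acid 1,7-lactone
Conditions: 1,2-dichlorobenzene (0.005 M), BHT (cat.), 180 °C, sealed tube
Reagents that add atoms: none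
Why: A thermal, concerted but asynchronous [4+2] cycloaddition joins the s-cis diene C10=C5–C6=C7 to the triple bond C8≡C9 of the tethered ynoate; the closest known type is the ester-tethered intramolecular Diels–Alder reaction of dienyl alkynoates. Ring B closes as the six-membered cycloaddition ring (a cyclohexa-1,4-diene with C5=C6 and C8=C9), and the δ-lactone C9–C11(=O)–O–C2–C1–C10 closes as the tether ring, fused to ring B along C9–C10 and bridging C2 and C10 of ring A. The only new stereocentre, quaternary C10, is controlled by C2: the four-atom tether lets the alkyne reach C10 only on the face that carries the pseudoaxial ester oxygen, so C9 ends cis to the C2 oxygen and the C10 methyl trans to it. The step needs regioselectivity (C9 to the fully substituted C10, C8 to C7) and facial selectivity; the tether length, which allows only the fused mode, and the single stereocentre C2 secure both. High dilution and a radical inhibitor should hold back intermolecular cycloaddition and polymerization, and the activated linear alkyne should keep the temperature below that at which a 1,5-hydrogen shift from the C10 methyl erodes the diene. The cost is the lactone-like s-cis ester geometry and the approach of the alkyne syn to the pseudoaxial C4 methyl, which is why this step carries the highest risk.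

Step 5
Reactants: 6 (7R,8aR)-7-hydroxy-2,5,5,8a-tetramethyl-3,5,6,7,8,8a-hexahydronaphthalene-1-carboxylic acid 1,7-lactone
Product: 7 methyl (7R,8aR)-7-hydroxy-2,5,5,8a-tetramethyl-3,5,6,7,8,8a-hexahydronaphthalene-1-carboxylate
Conditions: K2CO3 (0.2 equiv), MeOH, 0 °C
Reagents that add atoms: methanol, CO
Why: Carbonate-catalysed methanolysis (transesterification) of the strained bridged lactone frees the C2 hydroxyl and gives the C11 methyl ester, and the mild cold base should leave the skipped diene in place.

Step 6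
Reactants: 7 methyl (7R,8aR)-7-hydroxy-2,5,5,8a-tetramethyl-3,5,6,7,8,8a-hexahydronaphthalene-1-carboxylate
Product: 8 methyl (4aR,7R,8aR)-7-hydroxy-2,5,5,8a-tetramethyl-3,4,4a,5,6,7,8,8a-octahydronaphthalene-1-carboxylate
Conditions: H2 (3 atm), 10% Pd/C, EtOAc, rt
Reagents that add atoms: none
Why: Heterogeneous hydrogenation should reduce only the trisubstituted C5=C6 bond (the tetrasubstituted enoate is inert) and deliver hydrogen to C5 from the face opposite the angular C10 methyl, which sets the trans ring fusion.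

Step 7
Reactants: 8 methyl (4aR,7R,8aR)-7-hydroxy-2,5,5,8a-tetramethyl-3,4,4a,5,6,7,8,8a-octahydronaphthalene-1-carboxylate
Product: 10 methyl (1R,4aR,7R,8aR)-7-hydroxy-2,5,5,8a-tetramethyl-1,4,4a,5,6,7,8,8a-octahydronaphthalene-1-carboxylate, via dilithium dienolate 9 (not isolated)
Conditions: lithium diisopropylamide (3.2 equiv), THF–DMPU, −78 °C to −20 °C; inverse quench into AcOH/THF, −78 °C
Reagents that add atoms: none
Why: γ-Deprotonation of the twisted tetrasubstituted enoate at the ring methylene C7 gives the endocyclic dienolate (as in the β- to α-cyclogeranate deconjugation), and kinetic α-protonation at C9 opposite the axial C10 methyl gives the C7=C8 alkene with the equatorial ester (deconjugative protonation).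

Step 8
Reactants: 10 methyl (1R,4aR,7R,8aR)-7-hydroxy-2,5,5,8a-tetramethyl-1,4,4a,5,6,7,8,8a-octahydronaphthalene-1-carboxylate
Product: 12 (2R,4aR,8R,8aR)-8-ethenyl-4,4,7,8a-tetramethyl-1,2,3,4,4a,5,8,8a-octahydronaphthalen-2-ol, via aldehyde 11 (not isolated)
Conditions: i-Bu2AlH (2.3 equiv), CH2Cl2, −78 °C; then Ph3P=CH2 (from MePPh3Br and KN(SiMe3)2), THF, −78 °C to rt; aq potassium sodium tartrate
Reagents that add atoms: methyltriphenylphosphonium bromide, C[P+](c1ccccc1)(c1ccccc1)c1ccccc1.[Br-]
Why: Partial reduction of the ester to the aluminium hemiacetal followed by in situ Wittig methylenation converts C11 into the vinyl group C11=C12 without isolating the epimerizable β,γ-unsaturated aldehyde.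

Step 9
Reactants: 13 but-2-yn-1-ol
Product: 14 but-2-yn-1-yl acetate
Conditions: Ac2O, pyridine, DMAP (cat.), CH2Cl2, 0 °C
Reagents that add atoms: acetic anhydride, CC(=O)OC(C)=O
Why: Simple acyl transfer to the primary alcohol installs the acetate that the target carries at C15.

Step 10
Reactants: 14 but-2-yn-1-yl acetate
Product: 16 (2E)-3-iodobut-2-en-1-yl acetate, via alkenylzirconocene chloride 15 (not isolated)
Conditions: Cp2Zr(H)Cl (1.3 equiv), THF, rt, dark; then I2, 0 °C
Reagents that add atoms: iodine, II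
Why: Syn hydrozirconation should place zirconium on the alkyne carbon next to the small methyl group, and iodinolysis with retention gives the (E)-vinyl iodide (hydrozirconation–iodination); the regioisomeric β-acetoxy alkenylzirconium would eliminate to a volatile allene.

Step 11
Reactants: 12 (2R,4aR,8R,8aR)-8-ethenyl-4,4,7,8a-tetramethyl-1,2,3,4,4a,5,8,8a-octahydronaphthalen-2-ol; 16 (2E)-3-iodobut-2-en-1-yl acetate
Product: 18 (2E)-5-[(1R,4aR,7R,8aR)-7-hydroxy-2,5,5,8a-tetramethyl-1,4,4a,5,6,7,8,8a-octahydronaphthalen-1-yl]-3-methylpent-2-en-1-yl acetate, via bis(boryl) intermediate 17 (not isolated)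
Conditions: 9-BBN (2.5 equiv), THF, 0 °C to rt; then 16, Pd(dppf)Cl2 (5 mol%), AsPh3, aq K3PO4, DMF, rt
Reagents that add atoms: none
Why: 9-BBN hydroborates only the monosubstituted C11=C12 alkene at its terminus (and silences the hydroxyl as a borinate), and the B-alkyl Suzuki–Miyaura coupling forms C12–C13 with retention of the E geometry of the iodide, completing the side chain.

Step 12
Reactants: 18 (2E)-5-[(1R,4aR,7R,8aR)-7-hydroxy-2,5,5,8a-tetramethyl-1,4,4a,5,6,7,8,8a-octahydronaphthalen-1-yl]-3-methylpent-2-en-1-yl acetate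
Product: 19 (2E)-3-methyl-5-[(1R,4aR,8aR)-2,5,5,8a-tetramethyl-7-oxo-1,4,4a,5,6,7,8,8a-octahydronaphthalen-1-yl]pent-2-en-1-yl acetate
Conditions: Dess–Martin periodinane, CH2Cl2, rt
Reagents that add atoms: none
Why: Dess–Martin oxidation converts the secondary alcohol into the C2 ketone under neutral conditions that tolerate the allylic acetate and both trisubstituted alkenes.

Step 13
Reactants: 19 (2E)-3-methyl-5-[(1R,4aR,8aR)-2,5,5,8a-tetramethyl-7-oxo-1,4,4a,5,6,7,8,8a-octahydronaphthalen-1-yl]pent-2-en-1-yl acetate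
Product: 22 (2E)-5-[(1R,4aS,6S,8aS)-6-hydroxy-2,5,5,8a-tetramethyl-7-oxo-1,4,4a,5,6,7,8,8a-octahydronaphthalen-1-yl]-3-methylpent-2-en-1-yl acetate, via potassium enolate 20 (not isolated), via 3-epimer 21 (not isolated)
Conditions: KN(SiMe3)2 (1.1 equiv), THF, −78 °C; 2-(phenylsulfonyl)-3-phenyloxaziridine, −78 °C; aq NH4Cl; then DBU (0.2 equiv), CH2Cl2, rt
Reagents that add atoms: 2-(phenylsulfonyl)-3-phenyloxaziridine, O=S(=O)(N1OC1c1ccccc1)c1ccccc1
Why: The enolate should form toward C3 (as in 2-oxo-5α-steroids) and the oxaziridine should deliver oxygen axially, opposite the axial C4 and C10 methyls (Davis enolate hydroxylation); catalytic DBU then epimerizes C3 through the enediol to the hydrogen-bonded equatorial (3S) ketol, which is expected to be the thermodynamic isomer.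

Compound list
1 | (4R,6R)-4-hydroxy-2,2,6-trimethylcyclohexan-1-one (actinol) | C[C@@H]1C[C@@H](O)CC(C)(C)C1=O | starting material
2 | (1S,4R,6R)-1-ethenyl-2,2,6-trimethylcyclohexane-1,4-diol | C=C[C@@]1(O)C(C)(C)C[C@H](O)C[C@H]1C | intermediate
3 | but-2-ynoic acid | CC#CC(=O)O | starting material
4 | (1S,4S,5R)-4-ethenyl-4-hydroxy-3,3,5-trimethylcyclohexyl but-2-ynoate | C=C[C@@]1(O)C(C)(C)C[C@@H](OC(=O)C#CC)C[C@H]1C | intermediate
5 | (1S)-4-ethenyl-3,5,5-trimethylcyclohex-3-en-1-yl but-2-ynoate | CC#CC(=O)O[C@H]1CC(C)=C(C=C)C(C)(C)C1 | intermediate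
6 | (7R,8aR)-7-hydroxy-2,5,5,8a-tetramethyl-3,5,6,7,8,8a-hexahydronaphthalene-1-carboxylic acid 1,7-lactone (labdane C11 carbonyl bonded to the C2 oxygen) | O=C1O[C@@H]2CC(C)(C)C3=CCC(C)=C1[C@]3(C)C2 | intermediate
7 | methyl (7R,8aR)-7-hydroxy-2,5,5,8a-tetramethyl-3,5,6,7,8,8a-hexahydronaphthalene-1-carboxylate | COC(=O)C1=C(C)CC=C2C(C)(C)C[C@@H](O)C[C@@]12C | intermediate
8 | methyl (4aR,7R,8aR)-7-hydroxy-2,5,5,8a-tetramethyl-3,4,4a,5,6,7,8,8a-octahydronaphthalene-1-carboxylate | COC(=O)C1=C(C)CC[C@@H]2C(C)(C)C[C@@H](O)C[C@@]12C | intermediate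
9 | dilithium dienolate of 8 (lithium alkoxide at C2, lithium ester dienolate C7=C8–C9=C11; enolate geometry undefined) | COC(O[Li])=C1C(C)=CC[C@@H]2C(C)(C)C[C@@H](O[Li])C[C@@]12C | intermediate (not isolated)
10 | methyl (1R,4aR,7R,8aR)-7-hydroxy-2,5,5,8a-tetramethyl-1,4,4a,5,6,7,8,8a-octahydronaphthalene-1-carboxylate | COC(=O)[C@@H]1C(C)=CC[C@@H]2C(C)(C)C[C@@H](O)C[C@@]12C | intermediate
11 | (1R,4aR,7R,8aR)-7-hydroxy-2,5,5,8a-tetramethyl-1,4,4a,5,6,7,8,8a-octahydronaphthalene-1-carbaldehyde | O=C[C@@H]1C(C)=CC[C@@H]2C(C)(C)C[C@@H](O)C[C@@]12C | intermediate (not isolated)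
12 | (2R,4aR,8R,8aR)-8-ethenyl-4,4,7,8a-tetramethyl-1,2,3,4,4a,5,8,8a-octahydronaphthalen-2-ol | C=C[C@@H]1C(C)=CC[C@@H]2C(C)(C)C[C@@H](O)C[C@@]12C | intermediate
13 | but-2-yn-1-ol | CC#CCO | starting material
14 | but-2-yn-1-yl acetate | CC#CCOC(C)=O | intermediate
15 | [(2E)-4-acetoxybut-2-en-2-yl]chloridobis(cyclopentadienyl)zirconium | CC(=O)OC/C=C(\C)[Zr](Cl)(C1C=CC=C1)C1C=CC=C1 | intermediate (not isolated)
16 | (2E)-3-iodobut-2-en-1-yl acetate | CC(=O)OC/C=C(\C)I | intermediate
17 | C12 B-alkyl-9-borabicyclo[3.3.1]nonane and C2 O-borinate derived from 12 | C1CCC2CCCC1B2CC[C@@H]3C(C)=CC[C@@H]4C(C)(C)C[C@@H](OB5C6CCCC5CCC6)C[C@@]34C | intermediate (not isolated)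
18 | (2E)-5-[(1R,4aR,7R,8aR)-7-hydroxy-2,5,5,8a-tetramethyl-1,4,4a,5,6,7,8,8a-octahydronaphthalen-1-yl]-3-methylpent-2-en-1-yl acetate | CC(=O)OC/C=C(\C)CC[C@@H]1C(C)=CC[C@@H]2C(C)(C)C[C@@H](O)C[C@@]12C | intermediate
19 | (2E)-3-methyl-5-[(1R,4aR,8aR)-2,5,5,8a-tetramethyl-7-oxo-1,4,4a,5,6,7,8,8a-octahydronaphthalen-1-yl]pent-2-en-1-yl acetate | CC(=O)OC/C=C(\C)CC[C@@H]1C(C)=CC[C@@H]2C(C)(C)CC(=O)C[C@@]12C | intermediate
20 | potassium C2–C3 enolate of 19 | CC(=O)OC/C=C(\C)CC[C@@H]1C(C)=CC[C@@H]2C(C)(C)C=C(O[K])C[C@@]12C | intermediate (not isolated)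
21 | (2E)-5-[(1R,4aS,6R,8aS)-6-hydroxy-2,5,5,8a-tetramethyl-7-oxo-1,4,4a,5,6,7,8,8a-octahydronaphthalen-1-yl]-3-methylpent-2-en-1-yl acetate (3-epimer, axial hydroxyl) | CC(=O)OC/C=C(\C)CC[C@@H]1C(C)=CC[C@@H]2C(C)(C)[C@@H](O)C(=O)C[C@@]12C | intermediate (not isolated)
22 | (2E)-5-[(1R,4aS,6S,8aS)-6-hydroxy-2,5,5,8a-tetramethyl-7-oxo-1,4,4a,5,6,7,8,8a-octahydronaphthalen-1-yl]-3-methylpent-2-en-1-yl acetate (labdane numbering 3S,5S,9R,10S,13E) | CC(=O)OC/C=C(\C)CC[C@@H]1C(C)=CC[C@@H]2C(C)(C)[C@H](O)C(=O)C[C@@]12C | target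

Total steps: 13. Longest linear sequence: 11 (steps 1–8 and 11–13; steps 9 and 10 make the vinyl iodide).

Steps most likely to fail

Step 4. The ester may not reach the lactone-like s-cis geometry over the hindered face of the diene before a thermal 1,5-hydrogen shift or polymerization consumes the diene. The fallback gives up the tether and runs the cycloaddition between two molecules. It sets out from 5: K2CO3 in MeOH cleaves the butynoate and should give (1S)-4-ethenyl-3,5,5-trimethylcyclohex-3-en-1-ol F1, and TBSCl with imidazole gives the silyl ether tert-butyl{[(1S)-4-ethenyl-3,5,5-trimethylcyclohex-3-en-1-yl]oxy}dimethylsilane F2. Heating F2 neat with methyl but-2-ynoate at about 130 °C should give the adduct methyl (7R,8aR)-7-{[tert-butyl(dimethyl)silyl]oxy}-2,5,5,8a-tetramethyl-3,5,6,7,8,8a-hexahydronaphthalene-1-carboxylate F3. Here the half-chair with the equatorial silyloxy group places the pseudoaxial C4 methyl on the opposite face, so the alkyne should add cis to the oxygen as before, and the doubly alkylated terminus C10 should take the ester-bearing carbon. Bu4NF then removes the silyl group and the route is rejoined at 7.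

Step 7. The amide base may remove a proton from the C8 methyl, which lies syn to the ester, instead of from C7, so that protonation gives the exocyclic 8(17)-alkene. The fallback decides the regiochemistry while C5=C6 is still present and C7 is doubly allylic. It sets out from 7: KOt-Bu in t-BuOH/THF followed by kinetic protonation should give the 5,7-diene ester methyl (1R,7R,8aS)-7-hydroxy-2,5,5,8a-tetramethyl-1,5,6,7,8,8a-hexahydronaphthalene-1-carboxylate F4. Partial hydrogenation over Raney nickel in EtOH (the conditions that turn sterol 5,7-dienes into 7-enes with a trans ring fusion) should saturate C5=C6 only, and the route is rejoined at 10.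

Step 13. Enolization may run toward C1, or the enolate may be captured by the sulfonimine by-product. The fallback replaces the kinetic enolate by the thermodynamic silyl enol ether and a neutral oxidant. It sets out from 19: TMSOTf and Et3N should give the C2–C3 trimethylsilyl enol ether of 19 F5. One equivalent of dimethyldioxirane in acetone at −78 °C (the electron-rich enol ether should react before the trisubstituted alkenes), followed by citric acid in MeOH, gives the 3-epimer, and the route is rejoined at 21, which the DBU stage of step 13 converts into 22.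

Further compounds
F1 | step 4 | (1S)-4-ethenyl-3,5,5-trimethylcyclohex-3-en-1-ol | O[C@H]1CC(C)=C(C=C)C(C)(C)C1
F2 | step 4 | tert-butyl{[(1S)-4-ethenyl-3,5,5-trimethylcyclohex-3-en-1-yl]oxy}dimethylsilane | CC(C)(C)[Si](C)(C)O[C@H]1CC(C)=C(C=C)C(C)(C)C1
F3 | step 4 | methyl (7R,8aR)-7-{[tert-butyl(dimethyl)silyl]oxy}-2,5,5,8a-tetramethyl-3,5,6,7,8,8a-hexahydronaphthalene-1-carboxylate | COC(=O)C1=C(C)CC=C2C(C)(C)C[C@@H](O[Si](C)(C)C(C)(C)C)C[C@@]12C
F4 | step 7 | methyl (1R,7R,8aS)-7-hydroxy-2,5,5,8a-tetramethyl-1,5,6,7,8,8a-hexahydronaphthalene-1-carboxylate | COC(=O)[C@@H]1C(C)=CC=C2C(C)(C)C[C@@H](O)C[C@@]12C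
F5 | step 13 | C2–C3 trimethylsilyl enol ether of 19 | CC(=O)OC/C=C(\C)CC[C@@H]1C(C)=CC[C@@H]2C(C)(C)C=C(O[Si](C)(C)C)C[C@@]12C
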